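Ring A is cut at the two bonds that join its flanking carbonyl carbons to the CH(CH3) and C(CH3)2 carbons, so that the three central carbons come from 2-methylpentan-3-one and the spiro carbon C1′ with both carbonyls from a malonyl unit already built into ring B. The key step exploits this 1,3,5-trione pattern of ring A: in one flask the ketone is acylated at its CH2 carbon and then, as the dianion, at its isopropyl carbon, which closes ring A. The precursor is the ring B spiro malonate whose carboxyl cis to the C5′ isopropyl is an acid chloride and whose trans carboxyl is a methyl ester, so the configuration at C1′ is preset.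

Key step: step 10

Remark on labels: ring B is C1′ (the spiro carbon shared with ring A), C2′ (identical with pinane C2), C3′, C4′, C5′ (isopropyl); the pinane keeps C1 to C7, with C6 the gem-dimethyl bridge and C7 the CH2 bridge. Ring A is described in words. Going round from C1′ it holds the cis carbonyl carbon (the one on the ring B face of the C5′ isopropyl), the CH(CH3) carbon, the central C–O carbon, the C(CH3)2 carbon and the trans carbonyl carbon.

Remark on the chemistry: the two carboxyl groups on C1′ are diastereotopic, and they are told apart in steps 6 to 9 so that the pairing of ketone carbons with carboxyl carbons does not rest on a steric preference; the CH(CH3) carbon of trione 20 is enolised and is given no configuration.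

Step 1
Reactants: 1 (1R,5R)-(+)-α-pinene
Product: 4 (1R,5R)-(+)-β-pinene, via pinenylpotassium 2 (not isolated), via potassium trimethoxy(myrtenyl)borate 3 (not isolated)
Conditions: n-BuLi, KOt-Bu, hexane, rt; B(OMe)3, Et2O, −78 °C→rt; aq HCl
Reagents that add atoms: none
Why: Allylic metalation with the n-BuLi/KOt-Bu superbase removes a hydrogen of the C2 methyl group, boron takes the exocyclic CH2 terminus, and protonolysis of the allylborate with allylic transposition puts the proton on C3 and leaves the exocyclic alkene, a contra-thermodynamic alkene isomerisation that touches neither bridgehead.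

Step 2
Reactants: 4 (1R,5R)-(+)-β-pinene
Product: 6 (1S,5R)-(−)-nopinone, via spiro ozonide 5 (not isolated)
Conditions: O3, CH2Cl2, −78 °C; Me2S, −78 °C→rt
Reagents that add atoms: ozone, O=[O+][O-]
Why: Ozonolysis with reductive work-up cleaves the 1,1-disubstituted alkene to the ketone and formaldehyde, and the bridgehead centres are locked in the bicycle and cannot epimerise.

Step 3
Reactants: 6 (1S,5R)-(−)-nopinone; 7 dimethyl malonate
Product: 8 dimethyl 2-[(1S,5R)-6,6-dimethylbicyclo[3.1.1]heptan-2-ylidene]malonate
Conditions: TiCl4, pyridine, THF, 0 °C→rt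
Reagents that add atoms: none
Why: Knoevenagel condensation in its TiCl4/pyridine form, the usual way to condense a ketone with a malonic ester, in which the titanium enolate adds to the activated ketone and the titanium-bound aldolate eliminates irreversibly; no stereocentre is formed.

Step 4
Reactants: 8 dimethyl 2-[(1S,5R)-6,6-dimethylbicyclo[3.1.1]heptan-2-ylidene]malonate; 9 5-bromo-2-methylpent-2-ene
Product: 11 dimethyl 2-[(1S,2S,5R)-6,6-dimethyl-2-(4-methylpent-3-en-1-yl)bicyclo[3.1.1]heptan-2-yl]malonate, via (4-methylpent-3-en-1-yl)magnesium bromide 10 (not isolated)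
Conditions: 9, Mg, THF, rt→40 °C; then 8, CuBr·SMe2 (10 mol %), THF, −40→0 °C; aq NH4Cl
Reagents that add atoms: none
Why: Copper-catalysed conjugate addition of a Grignard reagent to an alkylidene malonate builds the quaternary C2, the organocopper attacking the face of C2 anti to the gem-dimethyl bridge (the face opened by the CH2 bridge, as in cuprate additions to other pinane enones), which places the chain anti and the malonate carbon syn to that bridge (2S).

Step 5
Reactants: 11 dimethyl 2-[(1S,2S,5R)-6,6-dimethyl-2-(4-methylpent-3-en-1-yl)bicyclo[3.1.1]heptan-2-yl]malonate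
Product: 12 dimethyl 5′-isopropenylspiro[pinane-2,2′-cyclopentane]-1′,1′-dicarboxylate (C1′ syn to the gem-dimethyl bridge at pinane C2; isopropenyl on the ring B face that carries pinane C3)
Conditions: Mn(OAc)3·2H2O (2.2 equiv), Cu(OAc)2·H2O (1 equiv), AcOH, 70 °C
Reagents that add atoms: none
Why: Oxidative free-radical cyclisation in which Mn(OAc)3 turns the malonate C–H into a malonyl radical that closes 5-exo-trig on the CH terminus of the trisubstituted alkene and Cu(OAc)2 oxidises the tertiary radical to the isopropenyl alkene, C5′ being set in the chair-like transition state that keeps the bulkier bridgehead branch (pinane C1) of the spiro carbon pseudo-equatorial and so puts the side chain on the ring B face that carries pinane C3.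

Step 6
Reactants: 12 dimethyl 5′-isopropenylspiro[pinane-2,2′-cyclopentane]-1′,1′-dicarboxylate
Product: 13 iodolactone methyl ester (carboxyl cis to the C5′ side chain closed as a γ-lactone on the C(CH3)(CH2I) carbon; trans carboxyl kept as CO2CH3)
Conditions: I2 (3 equiv), MeCN, rt, dark; aq Na2S2O3
Reagents that add atoms: iodine, [I][I]
Why: Iodolactonisation with ester participation (5-exo, Markovnikov), in which only the ester cis to the isopropenyl group can reach the iodonium ion and form a cis-fused γ-lactone while its methyl leaves as iodomethane, so that the two carboxyls are told apart and C1′ becomes a defined stereocentre; the new C(CH3)(CH2I) centre is of no consequence because step 7 removes it.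

Step 7
Reactants: 13 iodolactone methyl ester
Product: 14 5′-isopropenyl-1′-(methoxycarbonyl)spiro[pinane-2,2′-cyclopentane]-1′-carboxylic acid (CO2H cis to isopropenyl)
Conditions: Zn dust, AcOH, THF, rt
Reagents that add atoms: none
Why: Reductive β-elimination, in which zinc inserts into the C–I bond and the β-carboxylate leaves, restores the isopropenyl group and frees the cis carboxyl alone as the acid without touching a stereocentre of the ring system.

Step 8
Reactants: 14 5′-isopropenyl-1′-(methoxycarbonyl)spiro[pinane-2,2′-cyclopentane]-1′-carboxylic acid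
Product: 15 5′-isopropyl-1′-(methoxycarbonyl)spiro[pinane-2,2′-cyclopentane]-1′-carboxylic acid (CO2H cis to isopropyl)
Conditions: H2 (1 atm), PtO2, EtOAc, rt
Reagents that add atoms: none
Why: Catalytic hydrogenation of the unhindered 1,1-disubstituted alkene gives the isopropyl group and creates no stereocentre, platinum being chosen to keep double bond migration towards C5′, and with it epimerisation, low.

Step 9
Reactants: 15 5′-isopropyl-1′-(methoxycarbonyl)spiro[pinane-2,2′-cyclopentane]-1′-carboxylic acid
Product: 16 methyl 1′-(chlorocarbonyl)-5′-isopropylspiro[pinane-2,2′-cyclopentane]-1′-carboxylate (COCl cis to isopropyl)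
Conditions: (COCl)2, DMF (cat.), CH2Cl2, 0 °C→rt
Reagents that add atoms: oxalyl chloride, O=C(Cl)C(Cl)=O
Why: Acid chloride formation through the chloroiminium species made from oxalyl chloride and DMF should be clean because the α-carbon is quaternary, which rules out ketene formation and epimerisation, and the methyl ester is untouched.

Step 10
Reactants: 16 methyl 1′-(chlorocarbonyl)-5′-isopropylspiro[pinane-2,2′-cyclopentane]-1′-carboxylate; 17 2-methylpentan-3-one
Product: 20 spiro trione (ring A as 3,5,5-trimethylcyclohexane-2,4,6-trione spiro-fused at C1′; the carbonyl next to CH(CH3) cis to the C5′ isopropyl), via lithium enolate 18 (not isolated), via diketo ester 19 (not isolated)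
Conditions: 17 (2.2 equiv), LiN(i-Pr)2 (2.2 equiv), THF, −78 °C; 16, −78→0 °C; LiN(i-Pr)2 (3 equiv), 0→45 °C; aq HCl
Reagents that add atoms: none
Why: LiN(i-Pr)2 removes a CH2 hydrogen of 17 under kinetic control to give enolate 18, whose carbon attacks the acid chloride carbon (the future cis carbonyl) in preference to the far less electrophilic methyl ester, and the 1,3-diketone formed is deprotonated at once by the second equivalent of 18 to the lithium diketonate of 19; the further amide base then removes the methine hydrogen of the isopropyl ketone end, and this dianion carbon, the future C(CH3)2 carbon, adds to the ester carbonyl (the future trans carbonyl) and expels methoxide, which leaves 20 as the enolate of its CH(CH3) carbon. The closest known reaction type is the acylation of a ketone enolate with a malonic half-ester chloride followed by base-induced Claisen (Dieckmann) ring closure, the sequence used for 2,2,4,4-tetrasubstituted cyclohexane-1,3,5-triones of the syncarpic acid type, run here in one pot. Ring A closes in the 6-exo-trig mode, the attacked ester C=O lying outside the ring that forms. No face is selected in this step: the configuration at C1′ follows from which carboxyl carbon carries chlorine, and that was fixed in step 6 by the cis-only lactonisation onto the C5′ side chain, so the CH(CH3) carbon must end on the carbonyl cis to isopropyl and the C(CH3)2 carbon on the trans one, as in the target. The step needs acid chloride over ester chemoselectivity, CH2 over CH regioselectivity in the first acylation and C- over O-acylation; the reactivity gap between the two acyl groups and kinetic enolisation secure the first two, and an enol ester from O-acylation is itself an acyl donor towards 18 and should be funnelled to the chelated diketonate. The CH(CH3) carbon of 20 is enolised and carries no fixed configuration.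

Step 11
Reactants: 20 spiro trione
Product: 21 CNP0307059.1 (ring A as 4-methoxy-3,5,5-trimethylcyclohex-3-ene-2,6-dione spiro-fused at C1′)
Conditions: Me3SiCHN2, MeOH/PhMe (1:4), 0 °C→rt
Reagents that add atoms: (trimethylsilyl)diazomethane, C[Si](C)(C)C=[N+]=[N-]
Why: O-Methylation of the acidic enol that spans the cis carbonyl, the CH(CH3) carbon and the central carbonyl by the diazomethane equivalent should favour the central oxygen, whose carbon is flanked by C(CH3)2 and lies far from the crowded spiro carbon, and material methylated on the oxygen of the cis carbonyl can be separated and returned to 20 with dilute aqueous acid.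

Compound list

1 | (1R,5R)-(+)-α-pinene, (1R,5R)-2,6,6-trimethylbicyclo[3.1.1]hept-2-ene | CC1=CC[C@@H]2C[C@H]1C2(C)C | starting material
2 | pinenylpotassium (allylic potassium compound metalated at the C2 methyl group; bridgeheads as in 1) | [K+].[CH2-]C1=CC[C@@H]2C[C@H]1C2(C)C | intermediate
3 | potassium trimethoxy(myrtenyl)borate (boron on the exocyclic CH2 of the pin-2-ene; bridgeheads as in 1) | [K+].CO[B-](OC)(OC)CC1=CC[C@@H]2C[C@H]1C2(C)C | intermediate
4 | (1R,5R)-(+)-β-pinene, 6,6-dimethyl-2-methylidenebicyclo[3.1.1]heptane | C=C1CC[C@@H]2C[C@H]1C2(C)C | intermediate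
5 | spiro ozonide of 4 (1,2,4-trioxolane with pinane C2 as spiro carbon, configuration at that carbon undefined) | C1OOC2(O1)CC[C@@H]1C[C@H]2C1(C)C | intermediate
6 | (1S,5R)-(−)-nopinone, 6,6-dimethylbicyclo[3.1.1]heptan-2-one | O=C1CC[C@@H]2C[C@H]1C2(C)C | intermediate
7 | dimethyl malonate | COC(=O)CC(=O)OC | starting material
8 | dimethyl 2-[(1S,5R)-6,6-dimethylbicyclo[3.1.1]heptan-2-ylidene]malonate | COC(=O)C(C(=O)OC)=C1CC[C@@H]2C[C@H]1C2(C)C | intermediate
9 | 5-bromo-2-methylpent-2-ene | CC(C)=CCCBr | starting material
10 | (4-methylpent-3-en-1-yl)magnesium bromide | CC(C)=CCC[Mg]Br | intermediate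
11 | dimethyl 2-[(1S,2S,5R)-6,6-dimethyl-2-(4-methylpent-3-en-1-yl)bicyclo[3.1.1]heptan-2-yl]malonate (chain anti, malonate carbon syn to the gem-dimethyl bridge) | COC(=O)C(C(=O)OC)[C@@]1(CCC=C(C)C)CC[C@@H]2C[C@H]1C2(C)C | intermediate
12 | dimethyl 5′-isopropenylspiro[pinane-2,2′-cyclopentane]-1′,1′-dicarboxylate (C1′ syn and C3′ anti to the gem-dimethyl bridge at pinane C2; isopropenyl on the ring B face that carries pinane C3) | COC(=O)C3(C(=O)OC)[C@@H](C(C)=C)CC[C@@]31CC[C@@H]2C[C@H]1C2(C)C | intermediate
13 | iodolactone methyl ester (ring system as in 12; the carboxyl cis to the C5′ side chain closed as a cis-fused γ-lactone on the C(CH3)(CH2I) carbon, that carbon undefined; trans carboxyl as CO2CH3) | COC(=O)[C@]12C(=O)OC(C)(CI)[C@H]1CC[C@@]21CC[C@@H]2C[C@H]1C2(C)C | intermediate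
14 | 5′-isopropenyl-1′-(methoxycarbonyl)spiro[pinane-2,2′-cyclopentane]-1′-carboxylic acid (CO2H cis, CO2CH3 trans to isopropenyl) | COC(=O)[C@]1(C(=O)O)[C@@H](C(C)=C)CC[C@@]12CC[C@@H]3C[C@H]2C3(C)C | intermediate
15 | 5′-isopropyl-1′-(methoxycarbonyl)spiro[pinane-2,2′-cyclopentane]-1′-carboxylic acid (CO2H cis, CO2CH3 trans to isopropyl) | COC(=O)[C@]1(C(=O)O)[C@@H](C(C)C)CC[C@@]12CC[C@@H]3C[C@H]2C3(C)C | intermediate
16 | methyl 1′-(chlorocarbonyl)-5′-isopropylspiro[pinane-2,2′-cyclopentane]-1′-carboxylate (COCl cis, CO2CH3 trans to isopropyl) | COC(=O)[C@]1(C(Cl)=O)[C@@H](C(C)C)CC[C@@]12CC[C@@H]3C[C@H]2C3(C)C | intermediate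
17 | 2-methylpentan-3-one | CCC(=O)C(C)C | starting material
18 | lithium enolate of 17 at the CH2 carbon, lithium 2-methylpent-3-en-3-olate (alkene geometry not specified) | [Li+].CC=C([O-])C(C)C | intermediate
19 | methyl 1′-(2,4-dimethyl-3-oxopentanoyl)-5′-isopropylspiro[pinane-2,2′-cyclopentane]-1′-carboxylate (acyl group cis to isopropyl; present in the flask as its lithium enolate; CH(CH3) centre undefined) | COC(=O)[C@]1(C(=O)C(C)C(=O)C(C)C)[C@@H](C(C)C)CC[C@@]12CC[C@@H]3C[C@H]2C3(C)C | intermediate
20 | spiro trione (ring A as 3,5,5-trimethylcyclohexane-2,4,6-trione spiro-fused at C1′; the carbonyl next to CH(CH3) cis and the carbonyl next to C(CH3)2 trans to the C5′ isopropyl; CH(CH3) centre undefined) | O=C1C(C)C(=O)[C@@]2(C(=O)C1(C)C)[C@@H](C(C)C)CC[C@@]21CC[C@@H]2C[C@H]1C2(C)C | intermediate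
21 | CNP0307059.1 (ring A as 4-methoxy-3,5,5-trimethylcyclohex-3-ene-2,6-dione spiro-fused at C1′; enone carbonyl cis and the carbonyl next to C(CH3)2 trans to the C5′ isopropyl) | COC1=C(C)C(=O)[C@@]2(C(=O)C1(C)C)[C@@H](C(C)C)CC[C@@]21CC[C@@H]2C[C@H]1C2(C)C | target

Total step count: 11. Longest linear sequence: 11 steps (1 to 21).

Steps most likely to fail

Step 10. The first acylation takes place between two molecules at a carbonyl carbon flanked by a quaternary centre and the cis isopropyl group. It may stall or go to the enolate oxygen, and the diketonate may close through oxygen to an enol lactone instead of through carbon. Fallback: setting out from 16, the acid chloride is coupled with EtMgBr under CuI catalysis (THF, −78 °C), a small nucleophile that tolerates the crowding, to give the ethyl ketone methyl 5′-isopropyl-1′-propanoylspiro[pinane-2,2′-cyclopentane]-1′-carboxylate F1. The lithium enolate of F1 (LiN(i-Pr)2, THF, −78 °C) is then acylated on carbon with 1-(2-methylpropanoyl)benzotriazole, so that the bond made between two molecules is the one from the CH(CH3) carbon to the central carbonyl carbon and no longer the one from the cis carbonyl carbon to the CH(CH3) carbon. This should give 19 as an isolated compound, and LiN(i-Pr)2 (2.2 equiv, THF, 0→45 °C) closes the bond from the C(CH3)2 carbon to the trans carbonyl carbon, so the route is rejoined at 20.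

Step 5. Enolisation of the congested malonate towards Mn(OAc)3 may be slow, the tertiary radical may be oxidised on to the cation and lactonise, and the discrimination between the two faces at C5′ may be insufficient. Fallback: setting out from 11, allylic oxidation with SeO2 (cat.) and t-BuOOH in CH2Cl2 should give the (E)-allylic alcohol dimethyl 2-[(1S,2S,5R)-2-[(E)-5-hydroxy-4-methylpent-3-en-1-yl]-6,6-dimethylbicyclo[3.1.1]heptan-2-yl]malonate F2. Methyl chloroformate and pyridine convert it into the methyl carbonate dimethyl 2-[(1S,2S,5R)-2-[(E)-5-(methoxycarbonyloxy)-4-methylpent-3-en-1-yl]-6,6-dimethylbicyclo[3.1.1]heptan-2-yl]malonate F3. Pd(PPh3)4 in THF at 60 °C then ionises the carbonate to a 2-methylallyl palladium cation, and the malonate anion closes 5-exo at the secondary allyl terminus (Tsuji–Trost allylation), which rejoins the route at 12. In this ionic closure a chiral diphosphine ligand on palladium can be used to enforce the C5′ configuration.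

Step 3. The Lewis acid may open the strained cyclobutane next to the activated carbonyl, and the hindered ketone may condense incompletely. Fallback: setting out from 6, condensation with Meldrum's acid under piperidinium acetate catalysis with 4 Å molecular sieves, without any Lewis acid, should give 5-[(1S,5R)-6,6-dimethylbicyclo[3.1.1]heptan-2-ylidene]-2,2-dimethyl-1,3-dioxane-4,6-dione F4. Grignard reagent 10 adds to it in the conjugate sense from the face anti to the gem-dimethyl bridge to give 5-[(1S,2S,5R)-6,6-dimethyl-2-(4-methylpent-3-en-1-yl)bicyclo[3.1.1]heptan-2-yl]-2,2-dimethyl-1,3-dioxane-4,6-dione F5. Heating in methanol opens the dioxanedione to the malonic half ester 2-[(1S,2S,5R)-6,6-dimethyl-2-(4-methylpent-3-en-1-yl)bicyclo[3.1.1]heptan-2-yl]-3-methoxy-3-oxopropanoic acid F6, and Me3SiCHN2 esterifies it, so the route is rejoined at 11.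

Further compounds

F1 | step 10 | methyl 5′-isopropyl-1′-propanoylspiro[pinane-2,2′-cyclopentane]-1′-carboxylate (propanoyl cis to isopropyl) | COC(=O)[C@]1(C(=O)CC)[C@@H](C(C)C)CC[C@@]12CC[C@@H]3C[C@H]2C3(C)C
F2 | step 5 | dimethyl 2-[(1S,2S,5R)-2-[(E)-5-hydroxy-4-methylpent-3-en-1-yl]-6,6-dimethylbicyclo[3.1.1]heptan-2-yl]malonate | COC(=O)C(C(=O)OC)[C@@]1(CC/C=C(\C)CO)CC[C@@H]2C[C@H]1C2(C)C
F3 | step 5 | dimethyl 2-[(1S,2S,5R)-2-[(E)-5-(methoxycarbonyloxy)-4-methylpent-3-en-1-yl]-6,6-dimethylbicyclo[3.1.1]heptan-2-yl]malonate | COC(=O)C(C(=O)OC)[C@@]1(CC/C=C(\C)COC(=O)OC)CC[C@@H]2C[C@H]1C2(C)C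
F4 | step 3 | 5-[(1S,5R)-6,6-dimethylbicyclo[3.1.1]heptan-2-ylidene]-2,2-dimethyl-1,3-dioxane-4,6-dione | CC1(C)OC(=O)C(=C2CC[C@@H]3C[C@H]2C3(C)C)C(=O)O1
F5 | step 3 | 5-[(1S,2S,5R)-6,6-dimethyl-2-(4-methylpent-3-en-1-yl)bicyclo[3.1.1]heptan-2-yl]-2,2-dimethyl-1,3-dioxane-4,6-dione | CC1(C)OC(=O)C(C(=O)O1)[C@@]1(CCC=C(C)C)CC[C@@H]2C[C@H]1C2(C)C
F6 | step 3 | 2-[(1S,2S,5R)-6,6-dimethyl-2-(4-methylpent-3-en-1-yl)bicyclo[3.1.1]heptan-2-yl]-3-methoxy-3-oxopropanoic acid (malonate carbon undefined) | COC(=O)C(C(=O)O)[C@@]1(CCC=C(C)C)CC[C@@H]2C[C@H]1C2(C)C
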